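## Retrosynthetic overview

1. Target ⇐ fully protected trimer by one global hydrogenolysis (ten benzyl ethers, four diphenylmethylene ketals).
2. Protected trimer ⇐ C4(top)–C8(middle) bond: C4-activated tetra-O-benzylepicatechin plus a protected epicatechin-gallate dimer.
3. Dimer ⇐ C4(middle)–C8(bottom) bond between two copies of one protected epicatechin gallate, one of them oxidised at C4.
4. That monomer ⇐ (−)-epicatechin gallate by a single operation that closes two 2,2-diphenyl-1,3-benzodioxole rings at once (ring B catechol and galloyl diol) and benzylates the three remaining phenols.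
5. Ring order: the two dioxole rings are the only rings made (together, in the first step) and are reopened in the last step. The three pyran rings (ring C of each unit) and all C2/C3 stereocentres come intact from the two catechins. The two C4 stereocentres are set in the two couplings.

Reading of the target (one-line assumption): the SMILES is (−)-epicatechin-(4β→8)-(−)-epicatechin 3-O-gallate-(4β→8)-(−)-epicatechin 3-O-gallate, every unit 2R,3R (2,3-cis), both interflavan bonds 4β (3,4-trans).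

## Route

Step 1
Reactants: 1 (−)-epicatechin gallate; 2 dichlorodiphenylmethane; 3 benzyl bromide
Product: 5 5,7,5''-tri-O-benzyl-3',4':3'',4''-bis-O-(diphenylmethylene)-(−)-epicatechin gallate, via bis-ketal triol 4 (not isolated)
Conditions: Ph2CCl2 (2.3 equiv), Ph2O, 175 °C, 30 min, N2 sweep; cool to rt; DMF, K2CO3 (8 equiv), BnBr (3.6 equiv), rt, 16 h (one pot)
Reagents that add atoms: dichlorodiphenylmethane ClC(Cl)(c1ccccc1)c1ccccc1; benzyl bromide BrCc1ccccc1
Why: Double cyclic ketalisation with a geminal dichloride closes both five-membered 1,3-dioxole rings in the same operation (only the two ortho-diphenol pairs can cyclise, the meta-related 5,7-phenols and the odd galloyl phenol cannot), and the Williamson etherification that follows in the same flask caps those three phenols; no stereocentre is involved, and because the 4'-oxygen is tied up before base is added the quinone-methide route to C2 epimerisation is closed.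

Step 2
Reactants: 5 5,7,5''-tri-O-benzyl-3',4':3'',4''-bis-O-(diphenylmethylene)-(−)-epicatechin gallate; 6 2-ethoxyethanol
Product: 7 (2R,3R,4S)-4-(2-ethoxyethoxy) derivative of 5 (4β ether)
Conditions: DDQ (2.0 equiv), 2-ethoxyethanol (10 equiv), CH2Cl2, rt, 3 h
Reagents that add atoms: 2-ethoxyethanol CCOCCO
Why: DDQ benzylic oxidation (hydride abstraction at C4, the position activated by O1 and the 5,7-dialkoxy ring A) with capture of the cation by the alcohol anti to the 2-aryl and 3-acyloxy groups gives the 4β ether; the ketal carbons carry no hydrogen and so resist DDQ, and the C4 configuration is not critical because this centre is ionised again in step 3.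

Step 3
Reactants: 7 4β-(2-ethoxyethoxy) derivative of 5 (1.0 equiv); 5 protected epicatechin gallate (1.5 equiv)
Product: 8 protected dimer [unit of 5]-(4β→8)-[unit of 5]
Conditions: Yb(OTf)3 (1.0 equiv), CH2Cl2, 0 °C to rt
Reagents that add atoms: none
Why: Lewis-acid-promoted SN1-type Friedel–Crafts alkylation (interflavan coupling): Yb(OTf)3 ionises the C4 ether of 7 and C8 of 5, the most nucleophilic and least hindered position of its ring A, attacks the cation from the β-face, anti to the 3-O-galloyl group that shields the α-face by neighbouring-group participation, which sets the new C4 stereocentre as 4β (3,4-trans).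

Step 4
Reactants: 9 (−)-epicatechin; 3 benzyl bromide
Product: 10 5,7,3',4'-tetra-O-benzyl-(−)-epicatechin
Conditions: BnBr (4.4 equiv), K2CO3 (6 equiv), DMF, 0 °C to rt, 24 h
Reagents that add atoms: benzyl bromide BrCc1ccccc1
Why: Williamson ether synthesis: K2CO3 deprotonates only the four phenols, so the secondary 3-OH stays free, and the mild base at low temperature leaves C2 and C3 untouched.

Step 5
Reactants: 10 5,7,3',4'-tetra-O-benzyl-(−)-epicatechin; 6 2-ethoxyethanol
Product: 11 (2R,3R,4S)-5,7,3',4'-tetra-O-benzyl-4-(2-ethoxyethoxy)flavan-3-ol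
Conditions: DDQ (2.0 equiv), 2-ethoxyethanol (10 equiv), CH2Cl2, rt, 2 h
Reagents that add atoms: 2-ethoxyethanol CCOCCO
Why: Same DDQ benzylic oxidation as in step 2; the alcohol adds to the C4 cation anti to the α-oriented 2-aryl and 3-hydroxy groups, giving the 4β ether (2R,3R,4S).

Step 6
Reactants: 11 4β-(2-ethoxyethoxy)-tetra-O-benzylepicatechin (1.0 equiv); 8 protected dimer (1.0 equiv)
Product: 12 protected trimer [tetra-O-benzylepicatechin]-(4β→8)-[unit of 5]-(4β→8)-[unit of 5]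
Conditions: AgOTf (2.0 equiv), CH2Cl2, 0 °C to rt
Reagents that add atoms: none
Why: Second SN1-type Friedel–Crafts interflavan coupling: AgOTf ionises 11 and the cation is taken by C8 of the upper unit of 8, the only free C8 position and more nucleophilic and accessible than either C6, from the β-face anti to the α-oriented 2-aryl and 3-OH groups, which sets the top C4 stereocentre as 4β (3,4-trans).

Step 7
Reactants: 12 protected trimer
Product: 13 (−)-epicatechin-(4β→8)-(−)-epicatechin 3-O-gallate-(4β→8)-(−)-epicatechin 3-O-gallate (target)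
Conditions: H2 (1 atm), Pd(OH)2/C, THF/MeOH/H2O (20:1:1), rt, 12 h
Reagents that add atoms: none
Why: Catalytic hydrogenolysis over Pd(OH)2/C cleaves the ten benzyl ethers and the four diphenylmethylene ketals (all benzylic C–O bonds) under neutral conditions, leaving the two gallate esters, the acid-labile interflavan bonds and all eight stereocentres untouched.

## Compound list

1 | (−)-epicatechin gallate, (2R,3R)-2-(3,4-dihydroxyphenyl)-5,7-dihydroxychroman-3-yl 3,4,5-trihydroxybenzoate | O=C(O[C@@H]1Cc2c(O)cc(O)cc2O[C@@H]1c1ccc(O)c(O)c1)c1cc(O)c(O)c(O)c1 | starting material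

2 | dichlorodiphenylmethane | ClC(Cl)(c1ccccc1)c1ccccc1 | starting material

3 | benzyl bromide | BrCc1ccccc1 | starting material

4 | 3',4':3'',4''-bis-O-(diphenylmethylene)-(−)-epicatechin gallate, (2R,3R)-2-(2,2-diphenyl-1,3-benzodioxol-5-yl)-5,7-dihydroxychroman-3-yl 7-hydroxy-2,2-diphenyl-1,3-benzodioxole-5-carboxylate | O=C(O[C@@H]1Cc2c(O)cc(O)cc2O[C@@H]1c1ccc2OC(c3ccccc3)(c3ccccc3)Oc2c1)c1cc(O)c2OC(c3ccccc3)(c3ccccc3)Oc2c1 | intermediate

5 | 5,7,5''-tri-O-benzyl-3',4':3'',4''-bis-O-(diphenylmethylene)-(−)-epicatechin gallate, (2R,3R)-5,7-bis(benzyloxy)-2-(2,2-diphenyl-1,3-benzodioxol-5-yl)chroman-3-yl 7-(benzyloxy)-2,2-diphenyl-1,3-benzodioxole-5-carboxylate | O=C(O[C@@H]1Cc2c(OCc3ccccc3)cc(OCc3ccccc3)cc2O[C@@H]1c1ccc2OC(c3ccccc3)(c3ccccc3)Oc2c1)c1cc(OCc3ccccc3)c2OC(c3ccccc3)(c3ccccc3)Oc2c1 | intermediate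

6 | 2-ethoxyethanol | CCOCCO | starting material

7 | (2R,3R,4S)-4-(2-ethoxyethoxy) derivative of 5 (4β ether; 2,3-cis, 3,4-trans) | O=C(O[C@@H]1[C@@H](OCCOCC)c2c(OCc3ccccc3)cc(OCc3ccccc3)cc2O[C@@H]1c1ccc2OC(c3ccccc3)(c3ccccc3)Oc2c1)c1cc(OCc3ccccc3)c2OC(c3ccccc3)(c3ccccc3)Oc2c1 | intermediate

8 | protected dimer: two units with the protecting pattern of 5 joined C4(upper, 4β)→C8(lower); all C2/C3 are 2R,3R, upper 3,4-trans | O=C(O[C@@H]1[C@@H](c2c(OCc4ccccc4)cc(OCc4ccccc4)c3c2O[C@H](c2ccc4OC(c5ccccc5)(c5ccccc5)Oc4c2)[C@H](OC(=O)c2cc(OCc4ccccc4)c4OC(c5ccccc5)(c5ccccc5)Oc4c2)C3)c2c(OCc3ccccc3)cc(OCc3ccccc3)cc2O[C@@H]1c1ccc2OC(c3ccccc3)(c3ccccc3)Oc2c1)c1cc(OCc3ccccc3)c2OC(c3ccccc3)(c3ccccc3)Oc2c1 | intermediate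

9 | (−)-epicatechin, (2R,3R)-2-(3,4-dihydroxyphenyl)chroman-3,5,7-triol | O[C@@H]1Cc2c(O)cc(O)cc2O[C@@H]1c1ccc(O)c(O)c1 | starting material

10 | 5,7,3',4'-tetra-O-benzyl-(−)-epicatechin (2R,3R) | O[C@@H]1Cc2c(OCc3ccccc3)cc(OCc3ccccc3)cc2O[C@@H]1c1ccc(OCc2ccccc2)c(OCc2ccccc2)c1 | intermediate

11 | (2R,3R,4S)-5,7,3',4'-tetra-O-benzyl-4-(2-ethoxyethoxy)flavan-3-ol (4β ether) | O[C@@H]1[C@@H](OCCOCC)c2c(OCc3ccccc3)cc(OCc3ccccc3)cc2O[C@@H]1c1ccc(OCc2ccccc2)c(OCc2ccccc2)c1 | intermediate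

12 | protected trimer: tetra-O-benzylepicatechin-(4β→8)-[unit of 5]-(4β→8)-[unit of 5]; top 3-OH free | O=C(O[C@@H]1[C@@H](c2c(OCc4ccccc4)cc(OCc4ccccc4)c3c2O[C@H](c2ccc4OC(c5ccccc5)(c5ccccc5)Oc4c2)[C@H](OC(=O)c2cc(OCc4ccccc4)c4OC(c5ccccc5)(c5ccccc5)Oc4c2)C3)c2c(OCc3ccccc3)cc(OCc3ccccc3)c([C@H]3c4c(OCc5ccccc5)cc(OCc5ccccc5)cc4O[C@H](c4ccc(OCc5ccccc5)c(OCc5ccccc5)c4)[C@@H]3O)c2O[C@@H]1c1ccc2OC(c3ccccc3)(c3ccccc3)Oc2c1)c1cc(OCc3ccccc3)c2OC(c3ccccc3)(c3ccccc3)Oc2c1 | intermediate

13 | (−)-epicatechin-(4β→8)-(−)-epicatechin 3-O-gallate-(4β→8)-(−)-epicatechin 3-O-gallate (CNP0279403.1) | O=C(O[C@@H]1[C@@H](c2c(O)cc(O)c3c2O[C@H](c2ccc(O)c(O)c2)[C@H](OC(=O)c2cc(O)c(O)c(O)c2)C3)c2c(O)cc(O)c([C@H]3c4c(O)cc(O)cc4O[C@H](c4ccc(O)c(O)c4)[C@@H]3O)c2O[C@@H]1c1ccc(O)c(O)c1)c1cc(O)c(O)c(O)c1 | target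

## Step count and risks

Total step count: 7. Longest linear sequence: 5 steps (steps 1, 2, 3, 6, 7).

**Step 1.** The hot, HCl-releasing double ring closure telescoped with benzylation may cost the gallate ester, leave one ring unclosed, or carry intermolecular ketals into the alkylation. Fallback: assemble 5 by esterification instead of protecting intact epicatechin gallate. It sets out from 9: ketalisation with 2 (Ph2O, 175 °C) gives 3',4'-O-(diphenylmethylene)-(−)-epicatechin F1. Benzylation with 3 (K2CO3, DMF) gives 5,7-di-O-benzyl-3',4'-O-(diphenylmethylene)-(−)-epicatechin F2, with the 3-OH free. In parallel, purchased methyl gallate F3 is ketalised with 2 to methyl 7-hydroxy-2,2-diphenyl-1,3-benzodioxole-5-carboxylate F4. F4 is benzylated with 3 to methyl 7-(benzyloxy)-2,2-diphenyl-1,3-benzodioxole-5-carboxylate F5. Saponification (LiOH, THF/H2O) gives 7-(benzyloxy)-2,2-diphenyl-1,3-benzodioxole-5-carboxylic acid F6. Steglich esterification of F2 with F6 (EDC·HCl, DMAP, CH2Cl2) comes back to the route at 5.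

**Step 3.** Electrophile and nucleophile have the same ring A, so 7 can self-condense, 8 can react on, C6 attack can compete, and the ketals may suffer under Lewis acid. Fallback: use a far more nucleophilic partner so that cross-coupling wins at 1:1 stoichiometry. It sets out from 7 and from 4 (step 1 stopped after the ketalisation stage and 4 isolated). With catalytic Yb(OTf)3 in CH2Cl2/THF at 0 °C, the free 5,7-dihydroxy ring A of 4 captures the cation of 7 at C8. This gives the dimer triol [unit of 5]-(4β→8)-[unit of 4] F7. Benzylation of its three phenols with 3 (K2CO3, DMF) comes back to the route at 8.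

**Step 6.** Three ring A positions of 8 compete (upper C8, upper C6, lower C6) and the wanted site is hindered. Fallback: reverse the bond order with orthogonal C4 activation, so that the last coupling uses the monomer 5 as nucleophile. It sets out from 7: exchange of the ether for a thioether with 1,3-benzothiazole-2-thiol (catalytic Yb(OTf)3, CH2Cl2) gives the 4β-(1,3-benzothiazol-2-ylsulfanyl) analogue of 7 F8. Oxophilic activation of 11 (catalytic TMSOTf, CH2Cl2, −78 °C) leaves the thioether alone, and C8 of F8 takes the cation. This gives the top–middle dimer thioether tetra-O-benzylepicatechin-(4β→8)-[4β-(1,3-benzothiazol-2-ylsulfanyl) unit of 5] F9. Thiophilic activation of F9 with AgBF4 (THF, 0 °C) in the presence of 5 forms the middle–bottom bond and comes back to the route at 12.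

Further compounds

F1 | step 1 | 3',4'-O-(diphenylmethylene)-(−)-epicatechin | O[C@@H]1Cc2c(O)cc(O)cc2O[C@@H]1c1ccc2OC(c3ccccc3)(c3ccccc3)Oc2c1

F2 | step 1 | 5,7-di-O-benzyl-3',4'-O-(diphenylmethylene)-(−)-epicatechin | O[C@@H]1Cc2c(OCc3ccccc3)cc(OCc3ccccc3)cc2O[C@@H]1c1ccc2OC(c3ccccc3)(c3ccccc3)Oc2c1

F3 | step 1 | methyl gallate (purchased) | COC(=O)c1cc(O)c(O)c(O)c1

F4 | step 1 | methyl 7-hydroxy-2,2-diphenyl-1,3-benzodioxole-5-carboxylate | COC(=O)c1cc(O)c2OC(c3ccccc3)(c3ccccc3)Oc2c1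

F5 | step 1 | methyl 7-(benzyloxy)-2,2-diphenyl-1,3-benzodioxole-5-carboxylate | COC(=O)c1cc(OCc3ccccc3)c2OC(c3ccccc3)(c3ccccc3)Oc2c1

F6 | step 1 | 7-(benzyloxy)-2,2-diphenyl-1,3-benzodioxole-5-carboxylic acid | OC(=O)c1cc(OCc3ccccc3)c2OC(c3ccccc3)(c3ccccc3)Oc2c1

F7 | step 3 | dimer triol [unit of 5]-(4β→8)-[unit of 4] (lower unit 5,7,5''-OH free) | O=C(O[C@@H]1[C@@H](c2c(O)cc(O)c3c2O[C@H](c2ccc4OC(c5ccccc5)(c5ccccc5)Oc4c2)[C@H](OC(=O)c2cc(O)c4OC(c5ccccc5)(c5ccccc5)Oc4c2)C3)c2c(OCc3ccccc3)cc(OCc3ccccc3)cc2O[C@@H]1c1ccc2OC(c3ccccc3)(c3ccccc3)Oc2c1)c1cc(OCc3ccccc3)c2OC(c3ccccc3)(c3ccccc3)Oc2c1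

F8 | step 6 | 4β-(1,3-benzothiazol-2-ylsulfanyl) analogue of 7 | O=C(O[C@@H]1[C@@H](Sc3nc4ccccc4s3)c2c(OCc3ccccc3)cc(OCc3ccccc3)cc2O[C@@H]1c1ccc2OC(c3ccccc3)(c3ccccc3)Oc2c1)c1cc(OCc3ccccc3)c2OC(c3ccccc3)(c3ccccc3)Oc2c1

F9 | step 6 | tetra-O-benzylepicatechin-(4β→8)-[4β-(1,3-benzothiazol-2-ylsulfanyl) unit of 5] | O=C(O[C@@H]1[C@@H](Sc3nc4ccccc4s3)c2c(OCc3ccccc3)cc(OCc3ccccc3)c([C@H]3c4c(OCc5ccccc5)cc(OCc5ccccc5)cc4O[C@H](c4ccc(OCc5ccccc5)c(OCc5ccccc5)c4)[C@@H]3O)c2O[C@@H]1c1ccc2OC(c3ccccc3)(c3ccccc3)Oc2c1)c1cc(OCc3ccccc3)c2OC(c3ccccc3)(c3ccccc3)Oc2c1
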